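**Assumptions.** (a) Polycyclic intermediates use gibberellane numbering (C1–C20); α is the face of C20 and the 20→12 lactone, β is the face of H5 and H9; the SMILES strings define all stereochemistry. (b) The Meyers lactam alkylation follows its usual endo rule (second electrophile enters anti to the angular methyl); if the opposite sense were observed, the two alkylations would be run in reverse order. The route is a paper design and has not been run.

## Retrosynthetic overview

1. Target ⇐ late functional-group changes: the 19-allyl ester, the 2β,3β-diol from a 3-ketone (enolate hydroxylation, then axial-selective reduction), and the C7 acid from a CH2OBn group.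
2. Ring A ⇐ intermolecular Michael addition of the C10 β-keto lactone to allyl 3-oxopent-4-enoate, Knoevenagel closure (C4–C5), 1,4-reduction (5β-H), C4 methylation.
3. Ring B ⇐ intramolecular Claisen condensation of the lactone enolate (C10) onto the C8 acetate arm; the 20→12α lactone ⇐ reduction of a 12-ketone.
4. C9–C10 ⇐ intermolecular Mukaiyama–Michael addition of an acetate ketene silyl acetal to the exo face of bicyclo[3.2.1]octenone 16 (rings C and D).
5. 16 ⇐ gold-catalysed Conia-ene closure of an (R)-4-allyl-4-propargylcyclohexenone made by Meyers lactam chemistry. Ring order: C, D, lactone, B, A.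

## Route

Step 1
Reactants: 1 (S)-valinol; 2 5-oxohexanoic acid
Product: 3 (3S,8aR)-3-isopropyl-8a-methylhexahydro-5H-oxazolo[3,2-a]pyridin-5-one
Conditions: PhMe, reflux, Dean–Stark, 24 h
Reagents that add atoms: none
Why: Meyers bicyclic lactam formation (amide and N,O-ketal condensation); the valinol centre sets the angular carbon under thermodynamic control (methyl cis to isopropyl).

Step 2
Reactants: 3 Meyers lactam; 4 3-bromo-1-(trimethylsilyl)prop-1-yne
Product: 5 6-[3-(trimethylsilyl)prop-2-yn-1-yl] lactam (C6 epimer mixture)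
Conditions: LiN(i-Pr)2, THF, −78 °C; then 4, −78 → −20 °C
Reagents that add atoms: none
Why: Lactam enolate alkylation; the C6 configuration is irrelevant because it is re-enolised next, and the silyl cap removes the acidic alkyne C–H.

Step 3
Reactants: 5 mono-alkylated lactam; 6 allyl bromide
Product: 7 (3S,6R,8aR)-6-allyl-3-isopropyl-8a-methyl-6-[3-(trimethylsilyl)prop-2-yn-1-yl]hexahydro-5H-oxazolo[3,2-a]pyridin-5-one
Conditions: LiN(i-Pr)2, THF, DMPU, −78 °C; then 6, −78 °C; chromatography
Reagents that add atoms: none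
Why: Meyers endo-selective second enolate alkylation: allyl bromide enters anti to the angular methyl and fixes the quaternary carbon (future C8); the minor diastereomer is removed by chromatography.

Step 4
Reactants: 7 dialkylated lactam
Product: 11 (R)-4-allyl-4-(prop-2-yn-1-yl)cyclohex-2-en-1-one, via carbinolamine 8 (not isolated), via keto aldehyde 9 (not isolated), via silylalkynyl enone 10 (not isolated)
Conditions: NaAlH2(OCH2CH2OMe)2, PhMe, −20 → 0 °C; then 1 M Bu4N(H2PO4), EtOH/H2O, reflux; then KOH, EtOH, rt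
Reagents that add atoms: water, O
Why: Meyers reduction, hydrolysis and intramolecular aldol condensation release the auxiliary and give the 4,4-disubstituted cyclohexenone without touching the quaternary centre; KOH also cleaves the C–Si bond.

Step 5
Reactants: 11 (R)-4-allyl-4-(prop-2-yn-1-yl)cyclohex-2-en-1-one
Product: 12 2-[(1S)-4-oxo-1-(prop-2-yn-1-yl)cyclohex-2-en-1-yl]acetaldehyde
Conditions: OsO4 (2 mol%), NaIO4, 2,6-lutidine, dioxane/H2O, rt
Reagents that add atoms: sodium periodate, [Na+].[O-]I(=O)(=O)=O; osmium tetroxide (catalytic oxygen carrier), O=[Os](=O)(=O)=O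
Why: Lemieux–Johnson cleavage; the electron-rich monosubstituted alkene reacts ahead of the enone and the alkyne.

Step 6
Reactants: 12 aldehyde
Product: 14 methyl 2-[(1S)-4-oxo-1-(prop-2-yn-1-yl)cyclohex-2-en-1-yl]acetate, via carboxylic acid 13 (not isolated)
Conditions: NaClO2, NaH2PO4, 2-methyl-2-butene, t-BuOH/H2O, rt; then Me3SiCHN2, PhMe/MeOH, 0 °C
Reagents that add atoms: sodium chlorite, [Na+].[O-]Cl=O; trimethylsilyldiazomethane, C[Si](C)(C)C=[N+]=[N-]
Why: Pinnick oxidation followed by diazoalkane esterification; no stereocentre is involved.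

Step 7
Reactants: 14 enone ester
Product: 15 methyl 2-[(1S)-4-(tert-butyldimethylsilyloxy)-1-(prop-2-yn-1-yl)cyclohexa-2,4-dien-1-yl]acetate
Conditions: TBSOTf, Et3N, CH2Cl2, 0 °C
Reagents that add atoms: tert-butyldimethylsilyl triflate, CC(C)(C)[Si](C)(C)OS(=O)(=O)C(F)(F)F
Why: Soft enolisation of the enone at the α' carbon gives the cross-conjugated 2-silyloxydiene; the ester is not enolised under these conditions.

Step 8
Reactants: 15 silyl dienol ether
Product: 16 methyl 2-[(1S,5R)-6-methylidene-4-oxobicyclo[3.2.1]oct-2-en-1-yl]acetate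
Conditions: Ph3PAuCl (5 mol%), AgBF4 (5 mol%), PhMe/MeOH 10:1, rt
Reagents that add atoms: none
Why: Monovalent-gold-catalysed 5-exo-dig carbocyclisation of the silyl enol ether onto the alkyne (Conia-ene type) closes ring D with the exocyclic methylene; the C13 bridgehead is dictated by C8.

Step 9
Reactants: 16 bicyclic enone; 17 1-(tert-butyldimethylsilyloxy)-1-methoxyethene
Product: 18 dimethyl 2,2'-(6-methylidene-4-oxobicyclo[3.2.1]octane-1,2-diyl)diacetate (C9 chain exo; 9β-H)
Conditions: TiCl4 (1.1 equiv), CH2Cl2, −78 °C; then H2O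
Reagents that add atoms: none
Why: Mukaiyama–Michael addition; the ketene silyl acetal attacks C9 on the exo face, anti to the two-carbon bridge, so the new CH2CO2Me (C10, C20) is axial on ring C and H9 is β.

Step 10
Reactants: 18 keto diester
Product: 20 tricyclic lactone ester (rings C and D plus the 20→12α δ-lactone; C8 carries CH2CO2Me; C10 is CH2), via hydroxy diester 19 (not isolated)
Conditions: LiBH(s-Bu)3, THF, −78 °C; AcOH quench; then PPTS (cat.), PhMe, 80 °C
Reagents that add atoms: none
Why: The bulky hydride attacks the 12-ketone equatorially because the axial face is blocked by the syn-axial C9 chain; the resulting axial 12α-alcohol closes the δ-lactone onto the C20 ester (1,3-diaxial lactonisation).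

Step 11
Reactants: 20 lactone ester
Product: 21 tetracyclic β-keto lactone (ring B closed as the 5-ketone; C6 is CH2; 10β-H)
Conditions: LiN(SiMe3)2 (2.5 equiv), THF, −78 → 0 °C; then 1 M HCl
Reagents that add atoms: none
Why: Intramolecular Claisen (Dieckmann-type) condensation: the more acidic and less hindered lactone α-carbon C10 is acylated by the C8 acetate arm, which can only reach the endo face of C10, so ring B is cis-fused to the lactone.

Step 12
Reactants: 21 tetracyclic β-keto lactone; 22 benzyl chloromethyl ether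
Product: 23 6β-(benzyloxymethyl) tetracyclic β-keto lactone
Conditions: LiN(i-Pr)2 (2.2 equiv), THF, −78 → −30 °C; then 22 (1.0 equiv), −78 °C; AcOH quench
Reagents that add atoms: none
Why: Weiler-type dianion alkylation at the γ-carbon C6 brings in C7; the electrophile enters from the convex β-face, and C6 stays epimerisable until it is finally equilibrated in step 20.

Step 13
Reactants: 24 allyl acetate; 25 acrolein
Product: 26 allyl 3-hydroxypent-4-enoate (racemic)
Conditions: LiN(i-Pr)2, THF, −78 °C; then 25, −78 °C; AcOH quench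
Reagents that add atoms: none
Why: Ester enolate aldol addition (1,2) to acrolein; the carbinol stereocentre is destroyed in the next step.

Step 14
Reactants: 26 allyl 3-hydroxypent-4-enoate
Product: 27 allyl 3-oxopent-4-enoate
Conditions: CrO3, H2SO4, acetone, 0 °C; used at once
Reagents that add atoms: none
Why: Jones oxidation of the allylic alcohol gives the Nazarov-type vinyl ketone annulation reagent.

Step 15
Reactants: 23 6β-(benzyloxymethyl) β-keto lactone; 27 allyl 3-oxopent-4-enoate
Product: 28 Michael adduct (23 carrying the 10β-CH2CH2C(=O)CH2CO2allyl chain)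
Conditions: Et3N (0.2 equiv), CH2Cl2, 0 °C → rt
Reagents that add atoms: none
Why: Michael addition of the β-keto lactone, whose C10 is the only doubly activated carbon, to the vinyl ketone; only the exo face of C10 is open, so C1 ends β and C20 α.

Step 16
Reactants: 28 Michael adduct
Product: 29 allyl 7-(benzyloxy)-3-oxo-18-norgibberella-4,16-dien-19-oate 20→12α-lactone
Conditions: TiCl4, pyridine, THF, 0 °C → rt
Reagents that add atoms: none
Why: Intramolecular Knoevenagel condensation (Lehnert conditions) of the side-chain β-keto ester onto the C5 ketone closes ring A without alkoxide, which would cleave the β-keto lactone.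

Step 17
Reactants: 29 ring A alkylidene β-keto ester
Product: 30 allyl 7-(benzyloxy)-3-oxo-18-nor-5β-gibberell-16-en-19-oate 20→12α-lactone (C4 epimers plus enol)
Conditions: LiBH(s-Bu)3, THF, −78 °C; AcOH quench
Reagents that add atoms: none
Why: Conjugate (1,4) hydride reduction of the doubly activated alkene; hydride reaches C5 from the β-face opposite the angular lactone carbonyl, giving the trans A/B fusion.

Step 18
Reactants: 30 β-keto ester
Product: 31 allyl 7-(benzyloxy)-3-oxogibberell-16-en-19-oate 20→12α-lactone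
Conditions: K2CO3, MeI, acetone, 40 °C
Reagents that add atoms: iodomethane, CI
Why: C-alkylation of the β-keto ester enolate; MeI approaches C4 anti to the axial C20 carbonyl, so the methyl ends β (equatorial) and the ester α (axial).

Step 19
Reactants: 31 benzyl ether
Product: 32 allyl 7-hydroxy-3-oxogibberell-16-en-19-oate 20→12α-lactone
Conditions: BCl3, pentamethylbenzene, CH2Cl2, −78 °C; MeOH quench
Reagents that add atoms: none
Why: Lewis-acid debenzylation with a cation scavenger at low temperature, chosen because hydrogenolysis would reduce the exocyclic alkene.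

Step 20
Reactants: 32 primary alcohol
Product: 33 allyl 3,7-dioxogibberell-16-en-19-oate 20→12α-lactone (6β-formyl)
Conditions: Dess–Martin periodinane, CH2Cl2, rt; then DBU (0.3 equiv), CH2Cl2, rt
Reagents that add atoms: none
Why: Dess–Martin oxidation, then base equilibration of C6 to the more stable 6β-formyl epimer (trans to the quaternary C4 on C5).

Step 21
Reactants: 33 aldehyde
Product: 34 19-allyl ester of 3-oxogibberell-16-ene-7,19,20-trioic acid 20→12α-lactone
Conditions: NaClO2, NaH2PO4, 2-methyl-2-butene, t-BuOH/H2O, rt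
Reagents that add atoms: sodium chlorite, [Na+].[O-]Cl=O
Why: Pinnick oxidation; the scavenger protects the exocyclic alkene from hypochlorite.

Step 22
Reactants: 34 keto acid
Product: 35 19-allyl ester of 2β-hydroxy-3-oxogibberell-16-ene-7,19,20-trioic acid 20→12α-lactone
Conditions: KN(SiMe3)2 (2.5 equiv), THF, −78 °C; then 2-(phenylsulfonyl)-3-phenyloxaziridine, −78 °C; 1 M HCl
Reagents that add atoms: 2-(phenylsulfonyl)-3-phenyloxaziridine, O=S(=O)(c1ccccc1)N1OC1c1ccccc1
Why: Davis enolate hydroxylation; the 3-ketone enolises only toward C2, and the oxidant comes from the β-face because the α-face is blocked by the syn-axial C19 ester and C20.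

Step 23
Reactants: 35 α-hydroxy ketone
Product: 36 19-allyl ester of 2β,3β-dihydroxygibberell-16-ene-7,19,20-trioic acid 20→12α-lactone
Conditions: LiBH(s-Bu)3 (3.5 equiv), THF, −78 °C; 1 M HCl
Reagents that add atoms: none
Why: Equatorial attack of the bulky hydride on the 3-ketone gives the axial 3β-alcohol, cis to the 2β-hydroxyl, as known for 3-oxogibberellins.

Step 24
Reactants: 36 allyl ester
Product: 37 2β,3β-dihydroxygibberell-16-ene-7,19,20-trioic acid 20→12α-lactone (CNP0212122.1)
Conditions: Pd(PPh3)4 (5 mol%), morpholine, THF, rt; then dilute HCl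
Reagents that add atoms: none
Why: Tsuji–Trost deallylation with zerovalent palladium frees the hindered axial C19 acid under neutral conditions that leave the lactone, diol and exocyclic alkene intact.

## Compound list

1 | (S)-valinol | CC(C)[C@H](N)CO | starting material
2 | 5-oxohexanoic acid | CC(=O)CCCC(=O)O | starting material
3 | (3S,8aR)-3-isopropyl-8a-methylhexahydro-5H-oxazolo[3,2-a]pyridin-5-one | CC(C)[C@H]1CO[C@]2(C)CCCC(=O)N12 | intermediate
4 | 3-bromo-1-(trimethylsilyl)prop-1-yne | C[Si](C)(C)C#CCBr | starting material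
5 | 6-[3-(trimethylsilyl)prop-2-yn-1-yl] lactam (C6 epimers) | CC(C)[C@H]1CO[C@]2(C)CCC(CC#C[Si](C)(C)C)C(=O)N12 | intermediate
6 | allyl bromide | C=CCBr | starting material
7 | (3S,6R,8aR)-6-allyl-6-[3-(trimethylsilyl)prop-2-yn-1-yl] lactam | CC(C)[C@H]1CO[C@]2(C)CC[C@@](CC=C)(CC#C[Si](C)(C)C)C(=O)N12 | intermediate
8 | carbinolamine (lactam C=O reduced to CH–OH) | CC(C)[C@H]1CO[C@]2(C)CC[C@@](CC=C)(CC#C[Si](C)(C)C)C(O)N12 | intermediate
9 | (R)-2-allyl-5-oxo-2-[3-(trimethylsilyl)prop-2-yn-1-yl]hexanal | O=C[C@](CC=C)(CC#C[Si](C)(C)C)CCC(C)=O | intermediate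
10 | (R)-4-allyl-4-[3-(trimethylsilyl)prop-2-yn-1-yl]cyclohex-2-en-1-one | C[Si](C)(C)C#CC[C@@]1(CC=C)C=CC(=O)CC1 | intermediate
11 | (R)-4-allyl-4-(prop-2-yn-1-yl)cyclohex-2-en-1-one | C#CC[C@@]1(CC=C)C=CC(=O)CC1 | intermediate
12 | 2-[(1S)-4-oxo-1-(prop-2-yn-1-yl)cyclohex-2-en-1-yl]acetaldehyde | C#CC[C@@]1(CC=O)C=CC(=O)CC1 | intermediate
13 | 2-[(1S)-4-oxo-1-(prop-2-yn-1-yl)cyclohex-2-en-1-yl]acetic acid | C#CC[C@@]1(CC(=O)O)C=CC(=O)CC1 | intermediate
14 | methyl 2-[(1S)-4-oxo-1-(prop-2-yn-1-yl)cyclohex-2-en-1-yl]acetate | C#CC[C@@]1(CC(=O)OC)C=CC(=O)CC1 | intermediate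
15 | methyl 2-[(1S)-4-(tert-butyldimethylsilyloxy)-1-(prop-2-yn-1-yl)cyclohexa-2,4-dien-1-yl]acetate | C#CC[C@@]1(CC(=O)OC)C=CC(O[Si](C)(C)C(C)(C)C)=CC1 | intermediate
16 | methyl 2-[(1S,5R)-6-methylidene-4-oxobicyclo[3.2.1]oct-2-en-1-yl]acetate | C=C1C[C@]2(CC(=O)OC)C[C@H]1C(=O)C=C2 | intermediate
17 | 1-(tert-butyldimethylsilyloxy)-1-methoxyethene | C=C(OC)O[Si](C)(C)C(C)(C)C | starting material
18 | dimethyl 2,2'-(6-methylidene-4-oxobicyclo[3.2.1]octane-1,2-diyl)diacetate (C9 chain exo) | C=C1C[C@]2(CC(=O)OC)C[C@H]1C(=O)C[C@H]2CC(=O)OC | intermediate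
19 | 12α-hydroxy diester | C=C1C[C@]2(CC(=O)OC)C[C@H]1[C@@H](O)C[C@H]2CC(=O)OC | intermediate
20 | tricyclic 20→12α lactone with C8 CH2CO2Me arm | C=C1C[C@]2(CC(=O)OC)C[C@H]1[C@@H]1C[C@H]2CC(=O)O1 | intermediate
21 | tetracyclic β-keto lactone (5-oxo, 10β-H) | C=C1C[C@]23C[C@H]1[C@@H]1C[C@H]2[C@H](C(=O)C3)C(=O)O1 | intermediate
22 | benzyl chloromethyl ether | ClCOCc1ccccc1 | starting material
23 | 6β-(benzyloxymethyl) tetracyclic β-keto lactone | C=C1C[C@]23C[C@H]1[C@@H]1C[C@H]2[C@H](C(=O)[C@@H]3COCc4ccccc4)C(=O)O1 | intermediate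
24 | allyl acetate | CC(=O)OCC=C | starting material
25 | acrolein | C=CC=O | starting material
26 | allyl 3-hydroxypent-4-enoate (racemic) | C=CC(O)CC(=O)OCC=C | intermediate
27 | allyl 3-oxopent-4-enoate | C=CC(=O)CC(=O)OCC=C | intermediate
28 | Michael adduct (C10 quaternary, 10β side chain) | C=C1C[C@]23C[C@H]1[C@@H]1C[C@H]2[C@](CCC(=O)CC(=O)OCC=C)(C(=O)[C@@H]3COCc4ccccc4)C(=O)O1 | intermediate
29 | allyl 7-(benzyloxy)-3-oxo-18-norgibberella-4,16-dien-19-oate 20→12α-lactone | C=C1C[C@]23C[C@H]1[C@@H]1C[C@H]2[C@@]2(CCC(=O)C(C(=O)OCC=C)=C2[C@@H]3COCc4ccccc4)C(=O)O1 | intermediate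
30 | allyl 7-(benzyloxy)-3-oxo-18-nor-5β-gibberell-16-en-19-oate 20→12α-lactone (C4 unassigned) | C=C1C[C@]23C[C@H]1[C@@H]1C[C@H]2[C@@]2(CCC(=O)C(C(=O)OCC=C)[C@H]2[C@@H]3COCc4ccccc4)C(=O)O1 | intermediate
31 | allyl 7-(benzyloxy)-3-oxogibberell-16-en-19-oate 20→12α-lactone | C=C1C[C@]23C[C@H]1[C@@H]1C[C@H]2[C@@]2(CCC(=O)[C@@](C)(C(=O)OCC=C)[C@H]2[C@@H]3COCc4ccccc4)C(=O)O1 | intermediate
32 | allyl 7-hydroxy-3-oxogibberell-16-en-19-oate 20→12α-lactone | C=C1C[C@]23C[C@H]1[C@@H]1C[C@H]2[C@@]2(CCC(=O)[C@@](C)(C(=O)OCC=C)[C@H]2[C@@H]3CO)C(=O)O1 | intermediate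
33 | allyl 3,7-dioxogibberell-16-en-19-oate 20→12α-lactone (6β-formyl) | C=C1C[C@]23C[C@H]1[C@@H]1C[C@H]2[C@@]2(CCC(=O)[C@@](C)(C(=O)OCC=C)[C@H]2[C@@H]3C=O)C(=O)O1 | intermediate
34 | 19-allyl ester of 3-oxogibberell-16-ene-7,19,20-trioic acid 20→12α-lactone | C=C1C[C@]23C[C@H]1[C@@H]1C[C@H]2[C@@]2(CCC(=O)[C@@](C)(C(=O)OCC=C)[C@H]2[C@@H]3C(=O)O)C(=O)O1 | intermediate
35 | 19-allyl ester of 2β-hydroxy-3-oxogibberell-16-ene-7,19,20-trioic acid 20→12α-lactone | C=C1C[C@]23C[C@H]1[C@@H]1C[C@H]2[C@@]2(C[C@H](O)C(=O)[C@@](C)(C(=O)OCC=C)[C@H]2[C@@H]3C(=O)O)C(=O)O1 | intermediate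
36 | 19-allyl ester of 2β,3β-dihydroxygibberell-16-ene-7,19,20-trioic acid 20→12α-lactone | C=C1C[C@]23C[C@H]1[C@@H]1C[C@H]2[C@@]2(C[C@H](O)[C@H](O)[C@@](C)(C(=O)OCC=C)[C@H]2[C@@H]3C(=O)O)C(=O)O1 | intermediate
37 | 2β,3β-dihydroxygibberell-16-ene-7,19,20-trioic acid 20→12α-lactone (CNP0212122.1) | C=C1C[C@]23C[C@H]1[C@@H]1C[C@H]2[C@@]2(C[C@H](O)[C@H](O)[C@@](C)(C(=O)O)[C@H]2[C@@H]3C(=O)O)C(=O)O1 | target

## Step count and risks

Total steps: 24. Longest linear sequence: 22 (steps 1–12 and 15–24); steps 13–14 make reagent 27.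

Most likely to fail:

Step 9. The Mukaiyama–Michael addition must reach a β-carbon next to a quaternary bridgehead, with a Lewis acid beside an exocyclic alkene. The fallback sets out from 16: base-mediated addition of dimethyl malonate (NaOMe cat., MeOH, rt, or 10 kbar) gives the malonate adduct F1. Krapcho dealkoxycarbonylation (LiCl, wet DMSO, 150 °C) then removes one malonate ester and comes back to the route at 18.

Step 11. The Claisen closure of ring B relies on the lactone enolate forming and attacking the arm ester rather than the arm enolate opening the lactone. The fallback sets out from 20: LiOH (THF/H2O) followed by acidification gives the lactone acid F2 (the δ-lactone re-closes spontaneously). 1,1'-Carbonyldiimidazole converts it into the acyl imidazolide F3, and LiN(SiMe3)2 (2.2 equiv, THF, −78 °C) then acylates the lactone enolate irreversibly, coming back at 21.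

Step 17. Hydride has to reach a tetrasubstituted C5 flanked by a quaternary carbon, and from the β-face. The fallback sets out from 29 and replaces hydride delivery by electron transfer: SmI2 (2.5 equiv), THF/MeOH, −78 °C reduces the alkylidene β-keto ester by two single-electron transfers, with protonation of C5 on the open β-face. It comes back at 30 and forms no new compound (F0).

## Further compounds

F1 | step 9 | dimethyl 2-[1-(2-methoxy-2-oxoethyl)-6-methylidene-4-oxobicyclo[3.2.1]octan-2-yl]malonate (malonate adduct, C9 chain exo) | C=C1C[C@]2(CC(=O)OC)C[C@H]1C(=O)C[C@H]2C(C(=O)OC)C(=O)OC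
F2 | step 11 | lactone acid (20 with the C8 arm as CH2CO2H) | C=C1C[C@]2(CC(=O)O)C[C@H]1[C@@H]1C[C@H]2CC(=O)O1
F3 | step 11 | acyl imidazolide of F2 | C=C1C[C@]2(CC(=O)n3ccnc3)C[C@H]1[C@@H]1C[C@H]2CC(=O)O1
F0 | step 17 | none | none
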